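**Retrosynthetic overview** (chromene numbering: O1, C2, C3, C4, C4a, C5–C8, C8a)

1. Kumbicin C (13) ⇐ global deprotection (step 6) ⇐ twofold Suzuki–Miyaura coupling that attaches both ready-made indole rings to C5 and C8 of 5-bromo-8-iodo-2H-chromene 10 (step 5).
2. 10 ⇐ dehydration (step 4) of chroman-4-ol 9, which is cut in one operation into dibromoaldehyde 3 and the four-carbon chlorohydrin 4: C3–C4 by carbonyl addition of LiCH2C(CH3)2OLi, O1–C8a by capture of an aryne by the tethered alkoxide, and the aryl anion left at C8 is iodinated (step 3).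
3. Enabling feature: the benzene ring of 3 has a single C–H (future C8), lying between the C7 methoxy group and the C–Br of future C8a, and C8a is ortho to the formyl-bearing C4a. An aryne can therefore form only across C8–C8a, the O1–C2–C3 unit bridges the formyl carbon (C4) and C8a to close the pyran ring, and the carbanion expelled onto C8 sits where the second indole is needed.
4. Ring order: benzene ring bought with 1 and dressed in steps 1–2; pyran ring in step 3 (its C3=C4 double bond in step 4); the two indole rings are attached intact in step 5.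

Key step: step 3

Assumption: compounds 1, 4 and 11 are taken as purchasable; the C4 hydroxyl of 9 is an extra oxidation level that step 4 removes.

**Step 1**
Reactants: 1 2-bromo-5-hydroxy-4-methoxybenzaldehyde (6-bromoisovanillin)
Product: 2 2,6-dibromo-3-hydroxy-4-methoxybenzaldehyde
Conditions: Br2 (1.05 equiv), NaOAc, AcOH, rt
Reagents that add atoms: bromine, BrBr
Why: Electrophilic aromatic bromination (SEAr) in which the free phenol directs bromine to its only open ortho position (para is already brominated), as in the ortho-bromination of isovanillin itself, while the OMe-flanked C–H is much less activated.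

**Step 2**
Reactants: 2 2,6-dibromo-3-hydroxy-4-methoxybenzaldehyde
Product: 3 2,6-dibromo-4-methoxy-3-[(triisopropylsilyl)oxy]benzaldehyde
Conditions: TIPSOTf, 2,6-lutidine, CH2Cl2, 0 °C → rt
Reagents that add atoms: triisopropylsilyl trifluoromethanesulfonate, CC(C)[Si](OS(=O)(=O)C(F)(F)F)(C(C)C)C(C)C
Why: Silylation of a phenol with a silyl triflate and a hindered pyridine base, a standard protection that should work on this doubly ortho-substituted phenol and gives an ether bulky enough to resist organolithiums, LiTMP and silyl transfer to the alkoxides of step 3.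

**Step 3**
Reactants: 3 2,6-dibromo-4-methoxy-3-[(triisopropylsilyl)oxy]benzaldehyde; 4 1-chloro-2-methylpropan-2-ol
Product: 9 (±)-5-bromo-8-iodo-7-methoxy-2,2-dimethyl-6-[(triisopropylsilyl)oxy]chroman-4-ol, via β-oxido organolithium 5 (not isolated), via dilithium diolate 6 (not isolated), via aryne 7 (not isolated), via aryllithium 8 (not isolated)
Conditions: 4 (1.3 equiv), n-BuLi (1.3 equiv) then lithium naphthalenide (LiC10H8, 2.5 equiv), THF, −78 °C; 3 (1.0 equiv), −78 °C; LiTMP (2.5 equiv), −78 → −20 °C; I2 (4 equiv), −78 °C → rt; H2O
Reagents that add atoms: iodine, II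
Why: Proposed new method: a one-flask anionic (3+3) annulation in which the β-oxido organolithium 5 adds through carbon to the aldehyde of 3 (C3–C4 bond, diolate 6), LiTMP then removes the only aromatic hydrogen and loss of LiBr gives aryne 7, whose C8a is captured by the tethered tertiary alkoxide (O1–C8a bond) to give aryllithium 8, which is iodinated at C8. The closest known reaction types are the addition of β-oxido organolithiums made from chlorohydrins to aldehydes, the intramolecular capture of base-generated benzynes by tethered alkoxides to give chromans, and the iodination of aryllithiums; their merger in one flask is the new element. The pyran ring closes by a 6-exo-dig addition of the alkoxide to the aryne carbon remote from the methoxy group, the mode favoured both by the tether and by the inductive effect of the methoxy group, which places the new carbanion at C8 next to OMe. The only new stereocentre, C4, forms without control (racemate) and is erased by the dehydration of step 4. The step needs site selectivity between the two C–Br bonds flanking the carbinol and chemoselectivity for carbonyl addition over bromine–lithium exchange: the first is secured because only the C–Br next to the single C–H can give an aryne (the other bromine has no ortho hydrogen), the second by the much faster addition to the aldehyde at −78 °C and by using a non-nucleophilic amide base for the aryne stage.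

**Step 4**
Reactants: 9 (±)-5-bromo-8-iodo-7-methoxy-2,2-dimethyl-6-[(triisopropylsilyl)oxy]chroman-4-ol
Product: 10 5-bromo-8-iodo-7-methoxy-2,2-dimethyl-6-[(triisopropylsilyl)oxy]-2H-chromene
Conditions: TsOH·H2O (5 mol %), toluene, 60 °C
Reagents that add atoms: none
Why: Acid-catalysed E1 dehydration of a benzylic chroman-4-ol, the classical closing move of 2,2-dimethylchromene syntheses, eased by the para-methoxy (C7) and ortho-ether (O1) donors that stabilise the C4 cation; only C3 carries β-hydrogens, so a single alkene can form and the C4 stereocentre disappears.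

**Step 5**
Reactants: 10 5-bromo-8-iodo-7-methoxy-2,2-dimethyl-6-[(triisopropylsilyl)oxy]-2H-chromene; 11 tert-butyl 3-(4,4,5,5-tetramethyl-1,3,2-dioxaborolan-2-yl)indole-1-carboxylate (3 equiv)
Product: 12 di-tert-butyl 3,3'-{7-methoxy-2,2-dimethyl-6-[(triisopropylsilyl)oxy]-2H-chromene-5,8-diyl}bis(indole-1-carboxylate)
Conditions: Pd(OAc)2 (10 mol %), SPhos (20 mol %), K3PO4, toluene/H2O (10:1), 90 °C
Reagents that add atoms: none
Why: Twofold Suzuki–Miyaura cross-coupling with a dialkylbiarylphosphine ligand suited to di-ortho-substituted aryl halides, the C8 iodide expected to react before the C5 bromide and excess boronate compensating for protodeboronation; partial loss of Boc or silyl groups under the basic conditions is harmless because step 6 removes them all.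

**Step 6**
Reactants: 12 di-tert-butyl 3,3'-{7-methoxy-2,2-dimethyl-6-[(triisopropylsilyl)oxy]-2H-chromene-5,8-diyl}bis(indole-1-carboxylate)
Product: 13 Kumbicin C
Conditions: TBAF (1 M in THF, wet, 6 equiv), THF, rt → 65 °C, under Ar
Reagents that add atoms: none
Why: Fluoride-mediated global deprotection in which TBAF cleaves the aryl silyl ether at room temperature and, in refluxing THF, the two N-Boc carbamates of the weakly basic indole nitrogens (a known fluoride-induced carbamate cleavage), without touching the chromene double bond.

**Compound list**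

1 | 2-bromo-5-hydroxy-4-methoxybenzaldehyde | O=Cc1cc(O)c(OC)cc1Br | starting material
2 | 2,6-dibromo-3-hydroxy-4-methoxybenzaldehyde | O=Cc1c(Br)c(O)c(OC)cc1Br | intermediate
3 | 2,6-dibromo-4-methoxy-3-[(triisopropylsilyl)oxy]benzaldehyde | O=Cc1c(Br)c(O[Si](C(C)C)(C(C)C)C(C)C)c(OC)cc1Br | intermediate
4 | 1-chloro-2-methylpropan-2-ol | CC(C)(O)CCl | starting material
5 | lithium 1-lithio-2-methylpropan-2-olate, LiCH2C(CH3)2OLi (not isolated) | [Li]CC(C)(C)O[Li] | intermediate
6 | dilithium 1-{2,6-dibromo-4-methoxy-3-[(triisopropylsilyl)oxy]phenyl}-3-methylbutane-1,3-diolate, racemic (not isolated) | [Li]OC(CC(C)(C)O[Li])c1c(Br)c(O[Si](C(C)C)(C(C)C)C(C)C)c(OC)cc1Br | intermediate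
7 | aryne from 6 by loss of LiBr across the former C–H and C–Br carbons, racemic (not isolated) | [Li]OC(CC(C)(C)O[Li])C1=C(Br)C(O[Si](C(C)C)(C(C)C)C(C)C)=C(OC)C#C1 | intermediate
8 | lithium 5-bromo-8-lithio-7-methoxy-2,2-dimethyl-6-[(triisopropylsilyl)oxy]chroman-4-olate, racemic (not isolated) | CC1(C)CC(O[Li])c2c(Br)c(O[Si](C(C)C)(C(C)C)C(C)C)c(OC)c([Li])c2O1 | intermediate
9 | (±)-5-bromo-8-iodo-7-methoxy-2,2-dimethyl-6-[(triisopropylsilyl)oxy]chroman-4-ol (racemic at C4) | CC1(C)CC(O)c2c(Br)c(O[Si](C(C)C)(C(C)C)C(C)C)c(OC)c(I)c2O1 | intermediate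
10 | 5-bromo-8-iodo-7-methoxy-2,2-dimethyl-6-[(triisopropylsilyl)oxy]-2H-chromene | CC1(C)C=Cc2c(Br)c(O[Si](C(C)C)(C(C)C)C(C)C)c(OC)c(I)c2O1 | intermediate
11 | tert-butyl 3-(4,4,5,5-tetramethyl-1,3,2-dioxaborolan-2-yl)indole-1-carboxylate | CC(C)(C)OC(=O)n1cc(B2OC(C)(C)C(C)(C)O2)c2ccccc12 | starting material
12 | di-tert-butyl 3,3'-{7-methoxy-2,2-dimethyl-6-[(triisopropylsilyl)oxy]-2H-chromene-5,8-diyl}bis(indole-1-carboxylate) | CC1(C)C=Cc2c(-c3cn(C(=O)OC(C)(C)C)c4ccccc34)c(O[Si](C(C)C)(C(C)C)C(C)C)c(OC)c(-c3cn(C(=O)OC(C)(C)C)c4ccccc34)c2O1 | intermediate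
13 | Kumbicin C (no stereocentre) | COc1c(O)c(-c2c[nH]c3ccccc23)c2c(c1-c1c[nH]c3ccccc13)OC(C)(C)C=C2 | target

**Step count and risks**

Total step count: 6. Longest linear sequence: 6 steps (1 → 13).

Steps most likely to fail:

Step 3 (proposed one-flask annulation). The β-oxido organolithium may eliminate to isobutene before it adds. The aryllithium formed next to bromine may exchange or migrate halogen instead of losing LiBr. The aggregated lithium alkoxide may capture the aryne too slowly, so that external nucleophiles add, and the aryllithium may be protonated by the liberated amine before iodination. The fallback sets out from compound 3, uses only known reactions and avoids an aryne. Aldol addition of the lithium enolate of ethyl acetate (LDA, THF, −78 °C) should give ethyl 3-{2,6-dibromo-4-methoxy-3-[(triisopropylsilyl)oxy]phenyl}-3-hydroxypropanoate F1. Excess MeMgBr should convert the ester into 1-{2,6-dibromo-4-methoxy-3-[(triisopropylsilyl)oxy]phenyl}-3-methylbutane-1,3-diol F2. An intramolecular Ullmann-type etherification (CuI, 1,10-phenanthroline, Cs2CO3, toluene, 110 °C) should then close the pyran ring to 5-bromo-7-methoxy-2,2-dimethyl-6-[(triisopropylsilyl)oxy]chroman-4-ol F3; it is expected to engage the less hindered C–Br, the one with an ortho hydrogen. Iodination of the single remaining aryl C–H (NIS, DMF, rt) returns to the route at compound 9.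

Step 5. Protodeboronation of the indol-3-yl boronate may outrun transmetalation at the two di-ortho-substituted carbon–halogen bonds, so that coupling stops after one indole or the halide is reduced. The fallback sets out from compound 10 and changes both the organometallic partner and the nitrogen protection. Commercial 3-bromo-1-(triisopropylsilyl)indole is lithiated (t-BuLi, THF, −78 °C) and transmetalated with ZnCl2 to [1-(triisopropylsilyl)indol-3-yl]zinc chloride F4. A twofold Negishi coupling of this reagent with 10 (Pd(OAc)2, SPhos, THF, 60 °C) should give 7-methoxy-2,2-dimethyl-6-[(triisopropylsilyl)oxy]-5,8-bis[1-(triisopropylsilyl)indol-3-yl]-2H-chromene F5. TBAF at room temperature removes all three silyl groups, and the route is rejoined at the target 13.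

Step 6. Carbamate cleavage at the two hindered indoles may stay incomplete, and the electron-rich phenoxide (a hydroquinone mono-ether) may be oxidised under hot basic fluoride. The fallback sets out from compound 12 and uses an orthogonal two-stage sequence that never forms the phenoxide. Thermolysis of the two N-Boc groups without reagent (2,2,2-trifluoroethanol, 120 °C, sealed vessel) should give 3,3'-{7-methoxy-2,2-dimethyl-6-[(triisopropylsilyl)oxy]-2H-chromene-5,8-diyl}bis(1H-indole) F6. Buffered acidic fluoride (HF·pyridine, THF, 0 °C) then cleaves the aryl silyl ether and delivers 13.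

**Further compounds**

F1 | step 3 | ethyl 3-{2,6-dibromo-4-methoxy-3-[(triisopropylsilyl)oxy]phenyl}-3-hydroxypropanoate (racemic) | CCOC(=O)CC(O)c1c(Br)c(O[Si](C(C)C)(C(C)C)C(C)C)c(OC)cc1Br
F2 | step 3 | 1-{2,6-dibromo-4-methoxy-3-[(triisopropylsilyl)oxy]phenyl}-3-methylbutane-1,3-diol (racemic) | CC(C)(O)CC(O)c1c(Br)c(O[Si](C(C)C)(C(C)C)C(C)C)c(OC)cc1Br
F3 | step 3 | 5-bromo-7-methoxy-2,2-dimethyl-6-[(triisopropylsilyl)oxy]chroman-4-ol (racemic) | CC1(C)CC(O)c2c(Br)c(O[Si](C(C)C)(C(C)C)C(C)C)c(OC)cc2O1
F4 | step 5 | [1-(triisopropylsilyl)indol-3-yl]zinc chloride | Cl[Zn]c1cn([Si](C(C)C)(C(C)C)C(C)C)c2ccccc12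
F5 | step 5 | 7-methoxy-2,2-dimethyl-6-[(triisopropylsilyl)oxy]-5,8-bis[1-(triisopropylsilyl)indol-3-yl]-2H-chromene | CC1(C)C=Cc2c(-c3cn([Si](C(C)C)(C(C)C)C(C)C)c4ccccc34)c(O[Si](C(C)C)(C(C)C)C(C)C)c(OC)c(-c3cn([Si](C(C)C)(C(C)C)C(C)C)c4ccccc34)c2O1
F6 | step 6 | 3,3'-{7-methoxy-2,2-dimethyl-6-[(triisopropylsilyl)oxy]-2H-chromene-5,8-diyl}bis(1H-indole) | CC1(C)C=Cc2c(-c3c[nH]c4ccccc34)c(O[Si](C(C)C)(C(C)C)C(C)C)c(OC)c(-c3c[nH]c4ccccc34)c2O1
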